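## Retrosynthetic overview

1. Target 27 ⇐ methyl ester 26 (saponification) ⇐ α-peroxy aldehyde 25 (Wittig) ⇐ diol 24 (periodate cleavage).
2. Key disconnection: the bond from the alkenyl CH to dioxolane C5 of 24 ⇒ alkenyltrifluoroborate 22 + bridged peroxyketal 11. Enabling feature: C5 of the 1,2-dioxolane carries peroxide oxygen O1, so with one more oxygen it is a ketal carbon (latent peroxycarbenium ion), and it lies 1,3-cis to the C3 side arm across the five-membered ring. The arm's terminal oxygen can therefore be that second oxygen (temporary oxane ring, a 2,6,7-trioxabicyclo[3.2.1]octane) and hand the alkenyl group over on its own face.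
3. 11 ⇐ epoxy alcohol 8 (ozonolysis in MeOH, 5-exo epoxide opening, transketalisation) ⇐ Z-allylic alcohol 7 (Sharpless epoxidation) ⇐ skipped enynoate 5 (syn-ethylcupration) ⇐ 1 + 4.
4. 22 ⇐ alkenyl iodide 19 ⇐ alkyne 17 (carboalumination) ⇐ ester 15 (Johnson–Claisen chirality transfer) ⇐ (R)-allylic alcohol 14 (Sharpless kinetic resolution) ⇐ 12.
5. Ring order: oxirane (step 6) → 1,2-dioxolane, then oxane bridge (both step 7) → oxane opened in step 15. C3 is set by catalysis, C5 is relayed from C3, the side-chain centre comes from catalysis plus a [3,3] shift.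

Key step: step 15

Remark: C3/C4/C5 are the dioxolane locants of the target (C3 bears the acrylate, C5 the dienyl chain). In bicycle 11 the ketal carbon is C1 and the peroxide-bearing quaternary carbon is C5. The carbinol centre of the diol arm (11, 24) is sacrificial and is excised in step 16. Building blocks 1, 4 and 12 are assumed to be commercial.

## Route

Step 1
Reactants: 1 2-ethylacrolein (2-methylidenebutanal)
Product: 2 2-methylidenebutan-1-ol
Conditions: NaBH4, CeCl3·7H2O, MeOH, 0 °C
Reagents that add atoms: none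
Why: Luche 1,2-reduction of the enal reduces only the carbonyl group and leaves the 1,1-disubstituted alkene in place.

Step 2
Reactants: 2 2-methylidenebutan-1-ol
Product: 3 2-(bromomethyl)but-1-ene
Conditions: PBr3, Et2O, 0 °C
Reagents that add atoms: phosphorus tribromide, BrP(Br)Br
Why: Conversion of a primary allylic alcohol to the bromide with PBr3 is routine, and SN2 and SN2' give the same compound because the allyl unit is symmetrical about C2.

Step 3
Reactants: 3 2-(bromomethyl)but-1-ene; 4 methyl propiolate
Product: 5 methyl 5-methylidenehept-2-ynoate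
Conditions: CuI, K2CO3, Bu4NI (cat.), DMF, rt
Reagents that add atoms: none
Why: Copper(I)-mediated coupling of a terminal alkyne (as its copper acetylide) with an allylic bromide should give the skipped enynoate, the mild carbonate base limiting isomerisation to the allenoate.

Step 4
Reactants: 5 methyl 5-methylidenehept-2-ynoate
Product: 6 methyl (2Z)-3-ethyl-5-methylidenehept-2-enoate
Conditions: EtMgBr, CuBr·SMe2, THF, −78 °C; then 5; MeOH quench at −78 °C
Reagents that add atoms: ethylmagnesium bromide, CC[Mg]Br
Why: Organocopper conjugate addition to an ynoate is a syn-carbometallation, so protonation at −78 °C should place the new ethyl group cis to H and the 2-methylidenebutyl group cis to the ester (Z).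

Step 5
Reactants: 6 methyl (2Z)-3-ethyl-5-methylidenehept-2-enoate
Product: 7 (2Z)-3-ethyl-5-methylidenehept-2-en-1-ol
Conditions: DIBAL-H (2.2 equiv), CH2Cl2, −78 °C; Rochelle salt
Reagents that add atoms: none
Why: DIBAL-H 1,2-reduction of an enoate gives the allylic alcohol without touching either alkene or the Z geometry.

Step 6
Reactants: 7 (2Z)-3-ethyl-5-methylidenehept-2-en-1-ol
Product: 8 [(2S,3R)-3-ethyl-3-(2-methylidenebutyl)oxiran-2-yl]methanol
Conditions: Ti(OiPr)4 (10 mol%), L-(+)-diethyl tartrate (12 mol%), t-BuOOH, 4 Å MS, CH2Cl2, −20 °C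
Reagents that add atoms: tert-butyl hydroperoxide, CC(C)(C)OO
Why: Sharpless asymmetric epoxidation acts only on the allylic alkene, and L-(+)-tartrate should deliver oxygen to the face that gives the (2S,3R)-epoxide of this nerol-type Z-allylic alcohol, setting the tertiary C–O centre by catalyst control.

Step 7
Reactants: 8 [(2S,3R)-3-ethyl-3-(2-methylidenebutyl)oxiran-2-yl]methanol
Product: 11 (1R,4S,5S)-1,5-diethyl-2,6,7-trioxabicyclo[3.2.1]octan-4-ol, via methoxy hydroperoxide 9 (not isolated), via methoxydioxolane diol 10 (not isolated)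
Conditions: O3, CH2Cl2/MeOH (5:1), −78 °C; N2 purge; CSA (10 mol%), −78 → 0 °C; then concentrate, CH2Cl2, 4 Å MS, rt
Reagents that add atoms: ozone, [O-][O+]=O; methanol, CO (retained only in 9 and 10)
Why: Ozonolysis in methanol traps the disubstituted carbonyl oxide as α-methoxy hydroperoxide 9, whose OOH should open the oxirane 5-exo at the tertiary carbon with inversion under acid to give the (S)-configured peroxide-bearing quaternary centre of 10, and transketalisation by the primary hydroxyl then closes the oxane bridge, whose bridged geometry fixes the ketal carbon.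

Step 8
Reactants: 12 (2E)-pent-2-enal
Product: 13 rac-(4E)-hept-4-en-3-ol
Conditions: EtMgBr, THF, −78 → 0 °C; aq. work-up
Reagents that add atoms: ethylmagnesium bromide, CC[Mg]Br
Why: Grignard reagents add 1,2 to enals, giving the secondary allylic alcohol with the E alkene intact.

Step 9
Reactants: 13 rac-(4E)-hept-4-en-3-ol
Product: 14 (3R,4E)-hept-4-en-3-ol
Conditions: Ti(OiPr)4 (10 mol%), L-(+)-diisopropyl tartrate (15 mol%), t-BuOOH (0.6 equiv), 4 Å MS, CH2Cl2, −20 °C; recover unreacted alcohol
Reagents that add atoms: none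
Why: In the Sharpless kinetic resolution with L-(+)-tartrate the (S)-enantiomer of an (E)-secondary allylic alcohol is epoxidised much faster, so the (R)-alcohol should be recovered in high enantiomeric purity.

Step 10
Reactants: 14 (3R,4E)-hept-4-en-3-ol
Product: 15 ethyl (3R,4E)-3-ethylhept-4-enoate
Conditions: CH3C(OEt)3 (5 equiv), EtCO2H (cat.), 140 °C, EtOH distilled off
Reagents that add atoms: triethyl orthoacetate, CCOC(C)(OCC)OCC
Why: The Johnson–Claisen rearrangement proceeds through a chair transition state with the carbinol ethyl group equatorial, so the C–O stereocentre is transferred suprafacially to the new (R) C–C centre and the new alkene is E.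

Step 11
Reactants: 15 ethyl (3R,4E)-3-ethylhept-4-enoate
Product: 16 (3R,4E)-3-ethylhept-4-enal
Conditions: DIBAL-H (1.05 equiv), CH2Cl2, −78 °C; Rochelle salt
Reagents that add atoms: none
Why: At −78 °C DIBAL-H reduction of an ester stops at the aluminium hemiacetal and gives the aldehyde on work-up, and the stereocentre is β to the carbonyl and cannot epimerise.

Step 12
Reactants: 16 (3R,4E)-3-ethylhept-4-enal
Product: 17 (4R,5E)-4-ethyloct-5-en-1-yne
Conditions: dimethyl (1-diazo-2-oxopropyl)phosphonate, K2CO3, MeOH, 0 °C → rt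
Reagents that add atoms: dimethyl (1-diazo-2-oxopropyl)phosphonate, CC(=O)C(=[N+]=[N-])P(=O)(OC)OC
Why: The Ohira–Bestmann variant of the Seyferth–Gilbert homologation converts an enolisable aldehyde to the terminal alkyne under mild carbonate conditions.

Step 13
Reactants: 17 (4R,5E)-4-ethyloct-5-en-1-yne
Product: 19 (1E,4R,5E)-4-ethyl-1-iodo-2-methylocta-1,5-diene, via alkenyldimethylalane 18 (not isolated)
Conditions: Me3Al (2 equiv), Cp2ZrCl2 (20 mol%), CH2Cl2, 0 °C → rt; then I2, THF, −30 → 0 °C
Reagents that add atoms: trimethylaluminium, C[Al](C)C; iodine, II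
Why: Negishi zirconium-catalysed carboalumination adds Me and Al syn across the terminal alkyne (Me to the internal carbon) and iodinolysis occurs with retention, giving the E trisubstituted alkenyl iodide while the internal alkene is inert.

Step 14
Reactants: 19 (1E,4R,5E)-4-ethyl-1-iodo-2-methylocta-1,5-diene
Product: 22 potassium [(1E,4R,5E)-4-ethyl-2-methylocta-1,5-dien-1-yl]trifluoroborate, via alkenyllithium 20 (not isolated), via lithium alkenyltrimethoxyborate 21 (not isolated)
Conditions: t-BuLi (2.1 equiv), Et2O, −78 °C; B(OMe)3, −78 °C → rt; aq. KHF2, rt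
Reagents that add atoms: tert-butyllithium, [Li]C(C)(C)C (lithium retained only in 20 and 21); trimethyl borate, COB(OC)OC; potassium hydrogen difluoride, [K+].F[H-]F
Why: Lithium–iodine exchange, borate formation and fluoride exchange all proceed with retention of alkene geometry and give the bench-stable trifluoroborate.

Step 15
Reactants: 11 (1R,4S,5S)-1,5-diethyl-2,6,7-trioxabicyclo[3.2.1]octan-4-ol; 22 potassium [(1E,4R,5E)-4-ethyl-2-methylocta-1,5-dien-1-yl]trifluoroborate
Product: 24 (1S)-1-[(3S,5R)-3,5-diethyl-5-[(1E,4R,5E)-4-ethyl-2-methylocta-1,5-dien-1-yl]-1,2-dioxolan-3-yl]ethane-1,2-diol, via alkenyldifluoroborane 23 (not isolated)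
Conditions: 22 (1.5 equiv), BF3·OEt2 (1.5 equiv), CH2Cl2/MeCN, 0 °C, 20 min; then 11, −78 → −30 °C; aq. NaHCO3
Reagents that add atoms: none
Why: Proposed new method: alkenyldifluoroborane 23, released from 22 by fluoride abstraction, should be captured by the C4 hydroxyl and the neighbouring ether oxygen O2 of 11 and ionise the strained C1–O2 ketal bond to a peroxycarbenium ion (C1=O7+) that remains tethered to an alkoxy(alkenyl)fluoroborate, from which the alkenyl group migrates to C1 with retention of alkene geometry; the closest known reaction types are BF3-promoted couplings of potassium alkenyltrifluoroborates with O,O-acetals via oxocarbenium ions, hydroxyl-directed Petasis-type alkenyl transfer from boronate complexes, and Lewis-acid additions of allylsilanes and silyl enol ethers to peroxycarbenium ions from 3-alkoxy-1,2-dioxolanes. No ring is closed: the oxane ring of the bicycle is opened and the 1,2-dioxolane persists. The new quaternary stereocentre (dioxolane C5, R) is controlled by the C3 centre through the three-atom O–CH2–CH(OH) arm, which can reach only the face it has just left, so the alkenyl group should be delivered cis to the arm and trans to the C3 ethyl group (net retention at the ketal carbon). The step needs ionisation of the ether C–O bond rather than the C1–O7 bond of the peroxide (secured by the higher Lewis basicity of the ether oxygen, chelation by the adjacent hydroxyl and the absence of free BF3 after 1:1 pre-mixing) and internal rather than external delivery (secured by the tether and by the lack of a free nucleophilic borate once 22 is fully converted to 23).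

Step 16
Reactants: 24 (1S)-1-[(3S,5R)-3,5-diethyl-5-[(1E,4R,5E)-4-ethyl-2-methylocta-1,5-dien-1-yl]-1,2-dioxolan-3-yl]ethane-1,2-diol
Product: 25 (3S,5R)-3,5-diethyl-5-[(1E,4R,5E)-4-ethyl-2-methylocta-1,5-dien-1-yl]-1,2-dioxolane-3-carbaldehyde
Conditions: NaIO4, THF/H2O, 0 °C → rt; used crude
Reagents that add atoms: none
Why: Periodate glycol cleavage is inert toward dialkyl peroxides and alkenes and excises the sacrificial carbinol and CH2OH carbons, leaving the quaternary C3 centre untouched.

Step 17
Reactants: 25 (3S,5R)-3,5-diethyl-5-[(1E,4R,5E)-4-ethyl-2-methylocta-1,5-dien-1-yl]-1,2-dioxolane-3-carbaldehyde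
Product: 26 methyl (2E)-3-[(3S,5R)-3,5-diethyl-5-[(1E,4R,5E)-4-ethyl-2-methylocta-1,5-dien-1-yl]-1,2-dioxolan-3-yl]prop-2-enoate
Conditions: Ph3P=CHCO2Me, CH2Cl2, rt
Reagents that add atoms: methyl (triphenylphosphoranylidene)acetate, COC(=O)C=P(c1ccccc1)(c1ccccc1)c1ccccc1
Why: Wittig olefination with a stabilised ylide should give the E-enoate, the aldehyde having no α-hydrogen and the di-tertiary dialkyl peroxide being inert to the ylide.

Step 18
Reactants: 26 methyl (2E)-3-[(3S,5R)-3,5-diethyl-5-[(1E,4R,5E)-4-ethyl-2-methylocta-1,5-dien-1-yl]-1,2-dioxolan-3-yl]prop-2-enoate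
Product: 27 (2E)-3-[(3S,5R)-3,5-diethyl-5-[(1E,4R,5E)-4-ethyl-2-methylocta-1,5-dien-1-yl]-1,2-dioxolan-3-yl]prop-2-enoic acid (CNP0249416.2)
Conditions: LiOH, THF/MeOH/H2O, 0 °C → rt; then 1 M HCl to pH 3
Reagents that add atoms: lithium hydroxide, [Li+].[OH-]
Why: Saponification is compatible with this peroxide because both peroxide-bearing carbons are quaternary, so Kornblum–DeLaMare fragmentation is impossible.

## Compound list

1 | 2-ethylacrolein (2-methylidenebutanal) | CCC(=C)C=O | starting material
2 | 2-methylidenebutan-1-ol | CCC(=C)CO | intermediate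
3 | 2-(bromomethyl)but-1-ene | CCC(=C)CBr | intermediate
4 | methyl propiolate | COC(=O)C#C | starting material
5 | methyl 5-methylidenehept-2-ynoate | CCC(=C)CC#CC(=O)OC | intermediate
6 | methyl (2Z)-3-ethyl-5-methylidenehept-2-enoate | CCC(=C)C/C(CC)=C\C(=O)OC | intermediate
7 | (2Z)-3-ethyl-5-methylidenehept-2-en-1-ol | CCC(=C)C/C(CC)=C\CO | intermediate
8 | [(2S,3R)-3-ethyl-3-(2-methylidenebutyl)oxiran-2-yl]methanol | OC[C@@H]1O[C@]1(CC)CC(=C)CC | intermediate
9 | [(2S,3R)-3-ethyl-3-(2-hydroperoxy-2-methoxybutyl)oxiran-2-yl]methanol (epimers at the peroxyketal carbon) | OC[C@@H]1O[C@]1(CC)CC(CC)(OC)OO | intermediate (not isolated)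
10 | (1S)-1-[(3S)-3,5-diethyl-5-methoxy-1,2-dioxolan-3-yl]ethane-1,2-diol (C5 epimers) | OC[C@H](O)[C@]1(CC)CC(CC)(OC)OO1 | intermediate (not isolated)
11 | (1R,4S,5S)-1,5-diethyl-2,6,7-trioxabicyclo[3.2.1]octan-4-ol | CC[C@]12OC[C@H](O)[C@](CC)(C1)OO2 | intermediate
12 | (2E)-pent-2-enal | CC/C=C/C=O | starting material
13 | rac-(4E)-hept-4-en-3-ol | CC/C=C/C(O)CC | intermediate
14 | (3R,4E)-hept-4-en-3-ol | CC/C=C/[C@H](O)CC | intermediate
15 | ethyl (3R,4E)-3-ethylhept-4-enoate | CCOC(=O)C[C@@H](CC)/C=C/CC | intermediate
16 | (3R,4E)-3-ethylhept-4-enal | O=CC[C@@H](CC)/C=C/CC | intermediate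
17 | (4R,5E)-4-ethyloct-5-en-1-yne | C#CC[C@@H](CC)/C=C/CC | intermediate
18 | [(1E,4R,5E)-4-ethyl-2-methylocta-1,5-dien-1-yl]dimethylalane | CC/C=C/[C@H](CC)C/C(C)=C/[Al](C)C | intermediate (not isolated)
19 | (1E,4R,5E)-4-ethyl-1-iodo-2-methylocta-1,5-diene | CC/C=C/[C@H](CC)C/C(C)=C/I | intermediate
20 | [(1E,4R,5E)-4-ethyl-2-methylocta-1,5-dien-1-yl]lithium | CC/C=C/[C@H](CC)C/C(C)=C/[Li] | intermediate (not isolated)
21 | lithium [(1E,4R,5E)-4-ethyl-2-methylocta-1,5-dien-1-yl]trimethoxyborate | [Li+].CC/C=C/[C@H](CC)C/C(C)=C/[B-](OC)(OC)OC | intermediate (not isolated)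
22 | potassium [(1E,4R,5E)-4-ethyl-2-methylocta-1,5-dien-1-yl]trifluoroborate | [K+].CC/C=C/[C@H](CC)C/C(C)=C/[B-](F)(F)F | intermediate
23 | [(1E,4R,5E)-4-ethyl-2-methylocta-1,5-dien-1-yl]difluoroborane | CC/C=C/[C@H](CC)C/C(C)=C/B(F)F | intermediate (not isolated)
24 | (1S)-1-[(3S,5R)-3,5-diethyl-5-[(1E,4R,5E)-4-ethyl-2-methylocta-1,5-dien-1-yl]-1,2-dioxolan-3-yl]ethane-1,2-diol | CC/C=C/[C@H](CC)C/C(C)=C/[C@@]1(CC)C[C@]([C@@H](O)CO)(CC)OO1 | intermediate
25 | (3S,5R)-3,5-diethyl-5-[(1E,4R,5E)-4-ethyl-2-methylocta-1,5-dien-1-yl]-1,2-dioxolane-3-carbaldehyde | CC/C=C/[C@H](CC)C/C(C)=C/[C@@]1(CC)C[C@](C=O)(CC)OO1 | intermediate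
26 | methyl (2E)-3-[(3S,5R)-3,5-diethyl-5-[(1E,4R,5E)-4-ethyl-2-methylocta-1,5-dien-1-yl]-1,2-dioxolan-3-yl]prop-2-enoate | CC/C=C/[C@H](CC)C/C(C)=C/[C@@]1(CC)C[C@](/C=C/C(=O)OC)(CC)OO1 | intermediate
27 | (2E)-3-[(3S,5R)-3,5-diethyl-5-[(1E,4R,5E)-4-ethyl-2-methylocta-1,5-dien-1-yl]-1,2-dioxolan-3-yl]prop-2-enoic acid | CC/C=C/[C@H](CC)C/C(C)=C/[C@@]1(CC)C[C@](/C=C/C(=O)O)(CC)OO1 | target

## Step count and risks

Total step count: 18. Longest linear sequence: 11 steps (steps 1–7 or 8–14, then 15–18).

**Step 15 (the proposed new method).** Three processes may defeat it: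
- The boron Lewis acid may ionise the peroxide-side C–O bond or engage the O–O bond, followed by boron-to-oxygen migration of the alkenyl group (oxidative loss of the nucleophile and of the peroxide).
- External instead of internal delivery would attack the face trans to the arm and give poor facial selectivity.
- The tertiary allylic peroxide product may re-ionise and epimerise.

Fallback with known chemistry, setting out from 8 and 19 and returning at 24: ozonolysis of 8 with reductive work-up (O3, CH2Cl2, −78 °C; Me2S) would give keto epoxy alcohol 1-[(2R,3S)-2-ethyl-3-(hydroxymethyl)oxiran-2-yl]butan-2-one F1, in equilibrium with its cyclic hemiketal. Addition of alkenyllithium 20 (from 19 and t-BuLi as in step 14, 2.2 equiv, THF, −78 °C) to the ketone would give the tertiary allylic alcohol (4E,7R,8E)-7-ethyl-3-{[(2R,3S)-2-ethyl-3-(hydroxymethyl)oxiran-2-yl]methyl}-5-methylundeca-4,8-dien-3-ol F2 as a mixture of carbinol epimers. Concentrated ethereal H2O2 with catalytic acid would convert the tertiary allylic alcohol through its allyl cation into the tertiary allylic hydroperoxide [(2S,3R)-3-[(3E,6R,7E)-2,6-diethyl-2-hydroperoxy-4-methyldeca-3,7-dien-1-yl]-3-ethyloxiran-2-yl]methanol F3. F3 would open the oxirane 5-exo at the tertiary carbon with inversion and give 24 together with its C5 epimer (1S)-1-[(3S,5S)-3,5-diethyl-5-[(1E,4R,5E)-4-ethyl-2-methylocta-1,5-dien-1-yl]-1,2-dioxolan-3-yl]ethane-1,2-diol F4, to be separated by chromatography. This fallback gives up the stereochemical relay to C5 but uses only carbonyl addition, SN1 hydroperoxide formation and hydroperoxide–epoxide cyclisation.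

**Step 7.** The carbonyl oxide may be diverted (ozonide or oligomer formation instead of methanol capture). The α-methoxy hydroperoxide may undergo acid-induced Criegee-type fragmentation. The epoxide may be opened by methanol or in the 6-endo mode before the hydroperoxide attacks, and closure of the oxane bridge may be incomplete.

Fallback setting out from 8 and returning at 11, with the peroxide oxygens taken from H2O2 instead of ozone: perhydrolysis of 8 with anhydrous ethereal H2O2 and catalytic phosphomolybdic acid would open the oxirane at the tertiary carbon with inversion to the hydroperoxy diol (2S,3S)-3-ethyl-3-hydroperoxy-5-methylideneheptane-1,2-diol F5. Ozonolysis of F5 in CH2Cl2/MeOH would convert the methylidene group into the methoxy hydroperoxide (2S,3S)-3-ethyl-3,5-dihydroperoxy-5-methoxyheptane-1,2-diol F6. Catalytic CSA would then close the dioxolane by transperoxyketalisation and the oxane bridge by transketalisation to give 11.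

**Step 4.** The doubly activated CH2 of the skipped enynoate may be deprotonated, leading to isomerisation to an allenoate or conjugated dienoate. The alkenylcopper/allenolate intermediate may equilibrate before protonation, eroding the Z geometry on which the sense of the epoxidation depends.

Fallback setting out from 3 and returning at 7, bypassing 5 and 6: hydroalumination–iodination of commercial pent-2-yn-1-ol F7 (Red-Al, THF, 0 °C; then I2, −78 °C) would give (2Z)-3-iodopent-2-en-1-ol F8, its geometry fixed by the cyclic alkoxyalanate. Negishi coupling of F8 with (2-methylidenebutyl)zinc bromide F9, made from bromide 3 and zinc dust in THF, under Pd(PPh3)4 catalysis would replace iodine with retention and give 7 directly.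

## Further compounds

F1 | step 15 | 1-[(2R,3S)-2-ethyl-3-(hydroxymethyl)oxiran-2-yl]butan-2-one | OC[C@@H]1O[C@]1(CC)CC(=O)CC
F2 | step 15 | (4E,7R,8E)-7-ethyl-3-{[(2R,3S)-2-ethyl-3-(hydroxymethyl)oxiran-2-yl]methyl}-5-methylundeca-4,8-dien-3-ol (carbinol epimers) | OC[C@@H]1O[C@]1(CC)CC(O)(CC)/C=C(\C)C[C@@H](CC)/C=C/CC
F3 | step 15 | [(2S,3R)-3-[(3E,6R,7E)-2,6-diethyl-2-hydroperoxy-4-methyldeca-3,7-dien-1-yl]-3-ethyloxiran-2-yl]methanol (epimers at the hydroperoxide carbon) | OC[C@@H]1O[C@]1(CC)CC(OO)(CC)/C=C(\C)C[C@@H](CC)/C=C/CC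
F4 | step 15 | (1S)-1-[(3S,5S)-3,5-diethyl-5-[(1E,4R,5E)-4-ethyl-2-methylocta-1,5-dien-1-yl]-1,2-dioxolan-3-yl]ethane-1,2-diol | CC/C=C/[C@H](CC)C/C(C)=C/[C@]1(CC)C[C@]([C@@H](O)CO)(CC)OO1
F5 | step 7 | (2S,3S)-3-ethyl-3-hydroperoxy-5-methylideneheptane-1,2-diol | OC[C@H](O)[C@@](CC)(OO)CC(=C)CC
F6 | step 7 | (2S,3S)-3-ethyl-3,5-dihydroperoxy-5-methoxyheptane-1,2-diol (C5 epimers) | OC[C@H](O)[C@@](CC)(OO)CC(CC)(OC)OO
F7 | step 4 | pent-2-yn-1-ol | CCC#CCO
F8 | step 4 | (2Z)-3-iodopent-2-en-1-ol | OC/C=C(\I)CC
F9 | step 4 | (2-methylidenebutyl)zinc bromide | CCC(=C)C[Zn]Br
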